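**Retrosynthetic overview**

- The ten-membered carbocycle is closed last, at C1–C2, by a SmI2 Reformatsky-type aldol of a bromomethyl ketone onto the C1 aldehyde.
- The C6 angelate is installed by Mitsunobu inversion of the carbinol formed in the fragment coupling.
- Late fragment coupling: Nozaki–Hiyama allylation joins a 3-(bromomethyl)butenolide (C1, C7–C14) to a keto-aldehyde (C2–C6, C15), forming C6–C7 and unveiling the α-methylene lactone.
- West fragment: C10 from (R)-3-bromo-2-methylpropanol, C8 by catalytic asymmetric alkenylzinc addition, butenolide by RCM. East fragment: C4 by Cu(II)-box Mukaiyama aldol on biacetyl.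
- Ring order: butenolide (RCM) first, which becomes the α-methylene-γ-lactone in the coupling, then the carbocycle.

Assumption: atom labels C1–C15 follow germacrane numbering (lactone carbonyl C12, exocyclic methylene C13, methyls C14 on C10 and C15 on C4); the facial preferences of (−)-MIB and Cu(II)–tBu-box are taken from their established models.

**Route**

Step 1
Reactants: 1 (R)-3-bromo-2-methylpropan-1-ol
Product: 2 [(2R)-3-bromo-2-methylpropoxy]triethylsilane
Conditions: TESCl, imidazole, CH2Cl2, 0 °C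
Reagents that add atoms: chlorotriethylsilane, CC[Si](Cl)(CC)CC
Why: Silyl ether protection of the primary alcohol; the purchased stereocentre (future C10) is not touched.

Step 2
Reactants: 2 [(2R)-3-bromo-2-methylpropoxy]triethylsilane
Product: 4 (3S)-3-methyl-4-[(triethylsilyl)oxy]butanal, via Grignard reagent 3 (not isolated)
Conditions: Mg, THF, 40 °C; then DMF, 0 °C; aq NH4Cl
Reagents that add atoms: N,N-dimethylformamide, CN(C)C=O
Why: Bouveault formylation of the primary Grignard reagent adds the C8 aldehyde carbon without affecting the remote stereocentre.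

Step 3
Reactants: 4 (3S)-3-methyl-4-[(triethylsilyl)oxy]butanal; 5 hex-1-yne
Product: 8 (2S,4R,5E)-2-methyl-1-[(triethylsilyl)oxy]dec-5-en-4-ol, via alkenylborane 6 (not isolated), via alkenylzinc 7 (not isolated)
Conditions: 5, Cy2BH, toluene, 0 °C to rt; Me2Zn, −78 °C; (−)-MIB (5 mol%), then 4, −10 °C; aq NH4Cl
Reagents that add atoms: none
Why: Oppolzer–Walsh catalytic asymmetric alkenylzinc addition (hydroboration, B-to-Zn transmetalation), in which the (−)-MIB zinc catalyst delivers the alkenyl group to the Si face of the aldehyde and so sets C8 as 4R under catalyst control.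

Step 4
Reactants: 9 2-(bromomethyl)prop-2-enoic acid
Product: 10 2-(bromomethyl)prop-2-enoyl chloride
Conditions: (COCl)2, cat. DMF, CH2Cl2, 0 °C to rt; distil
Reagents that add atoms: oxalyl chloride, O=C(Cl)C(=O)Cl
Why: Acid chloride formation under neutral Vilsmeier-type activation leaves the allylic bromide intact.

Step 5
Reactants: 8 (2S,4R,5E)-2-methyl-1-[(triethylsilyl)oxy]dec-5-en-4-ol; 10 2-(bromomethyl)prop-2-enoyl chloride
Product: 11 (2S,4R,5E)-2-methyl-1-[(triethylsilyl)oxy]dec-5-en-4-yl 2-(bromomethyl)prop-2-enoate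
Conditions: 2,6-lutidine, CH2Cl2, −20 to 0 °C
Reagents that add atoms: none
Why: O-acylation with a hindered, weakly nucleophilic base avoids SN2′ attack on the allylic bromide, and the C8–O bond is not broken so its configuration is retained.

Step 6
Reactants: 11 (2S,4R,5E)-2-methyl-1-[(triethylsilyl)oxy]dec-5-en-4-yl 2-(bromomethyl)prop-2-enoate
Product: 12 (5R)-3-(bromomethyl)-5-{(2S)-2-methyl-3-[(triethylsilyl)oxy]propyl}furan-2(5H)-one
Conditions: Grubbs II (5 mol%), CH2Cl2 (0.01 M), 40 °C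
Reagents that add atoms: none
Why: Ring-closing metathesis between the acrylate and the allylic alkene forms the butenolide with loss of hex-1-ene, and no stereocentre is involved.

Step 7
Reactants: 13 S-ethyl ethanethioate
Product: 15 {[1-(ethylsulfanyl)ethenyl]oxy}(trimethyl)silane, via lithium enolate 14 (not isolated)
Conditions: LDA, THF, −78 °C; then TMSCl, −78 °C to rt
Reagents that add atoms: chlorotrimethylsilane, C[Si](C)(C)Cl
Why: O-silylation of the kinetic thioester enolate gives the silyl ketene thioacetal needed for the Mukaiyama aldol.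

Step 8
Reactants: 15 {[1-(ethylsulfanyl)ethenyl]oxy}(trimethyl)silane; 16 butane-2,3-dione
Product: 18 S-ethyl (3R)-3-hydroxy-3-methyl-4-oxopentanethioate, via silyl ether 17 (not isolated)
Conditions: Cu(OTf)2 (10 mol%), (R,R)-tBu-box (11 mol%), THF, −78 °C; then 1 M HCl
Reagents that add atoms: none
Why: Evans Cu(II)-bis(oxazoline) catalysed Mukaiyama aldol, in which the diketone chelates square-planar copper and the (R,R)-ligand exposes the Re face of the bound ketone, setting the tertiary carbinol C4 as R.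

Step 9
Reactants: 18 S-ethyl (3R)-3-hydroxy-3-methyl-4-oxopentanethioate
Product: 19 S-ethyl (3R)-3-(acetyloxy)-3-methyl-4-oxopentanethioate
Conditions: Ac2O, Sc(OTf)3 (2 mol%), MeCN, −20 °C
Reagents that add atoms: acetic anhydride, CC(=O)OC(C)=O
Why: Lewis-acid catalysed acylation acetylates the tertiary alcohol without base, avoiding retro-aldol and E1cB pathways, and leaves the C4–O bond intact.

Step 10
Reactants: 19 S-ethyl (3R)-3-(acetyloxy)-3-methyl-4-oxopentanethioate
Product: 20 (3R)-3-methyl-1,4-dioxopentan-3-yl acetate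
Conditions: Et3SiH, 10% Pd/C, acetone, rt
Reagents that add atoms: none
Why: Fukuyama reduction converts the thioester into the aldehyde (C6) chemoselectively in the presence of the ketone and the acetate.

Step 11
Reactants: 12 (5R)-3-(bromomethyl)-5-{(2S)-2-methyl-3-[(triethylsilyl)oxy]propyl}furan-2(5H)-one; 20 (3R)-3-methyl-1,4-dioxopentan-3-yl acetate
Product: 22 (4R,5R)-4-[(1S,3R)-3-(acetyloxy)-1-hydroxy-3-methyl-4-oxopentyl]-3-methylidene-5-{(2S)-2-methyl-3-[(triethylsilyl)oxy]propyl}oxolan-2-one, via allylchromium 21 (not isolated)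
Conditions: CrCl2 (4 equiv), THF, 0 °C to rt; aq NH4Cl
Reagents that add atoms: none
Why: Nozaki–Hiyama allylation, in which the ring-locked (E)-allylchromium reacts at C7 through a Zimmerman–Traxler chair on the face anti to the C8 side chain, giving the 7,8-trans α-methylene lactone and the 6,7-anti carbinol (6S) and attacking the aldehyde in preference to the ketone.

Step 12
Reactants: 22 (4R,5R)-4-[(1S,3R)-3-(acetyloxy)-1-hydroxy-3-methyl-4-oxopentyl]-3-methylidene-5-{(2S)-2-methyl-3-[(triethylsilyl)oxy]propyl}oxolan-2-one; 23 (2Z)-2-methylbut-2-enoic acid (angelic acid)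
Product: 24 (1R,3R)-3-(acetyloxy)-3-methyl-1-[(2R,3S)-4-methylidene-2-{(2S)-2-methyl-3-[(triethylsilyl)oxy]propyl}-5-oxooxolan-3-yl]-4-oxopentyl (2Z)-2-methylbut-2-enoate
Conditions: PPh3, DIAD (betaine pre-formed), toluene, 0 °C to rt
Reagents that add atoms: none
Why: Mitsunobu esterification, in which SN2 displacement of the oxyphosphonium by angelate inverts C6 to the required R configuration and introduces the Z-ester without nucleophilic catalysts that would isomerise it to tiglate.

Step 13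
Reactants: 24 (1R,3R)-3-(acetyloxy)-3-methyl-1-[(2R,3S)-4-methylidene-2-{(2S)-2-methyl-3-[(triethylsilyl)oxy]propyl}-5-oxooxolan-3-yl]-4-oxopentyl (2Z)-2-methylbut-2-enoate
Product: 26 (1R,3R)-3-(acetyloxy)-5-bromo-3-methyl-1-[(2R,3S)-4-methylidene-2-{(2S)-2-methyl-3-[(triethylsilyl)oxy]propyl}-5-oxooxolan-3-yl]-4-oxopentyl (2Z)-2-methylbut-2-enoate, via silyl enol ether 25 (not isolated)
Conditions: TMSOTf, Et3N, CH2Cl2, −78 to 0 °C; then NBS, THF, −78 °C
Reagents that add atoms: N-bromosuccinimide, O=C1CCC(=O)N1Br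
Why: Enol silane formation followed by electrophilic bromination is regiodefined because the ketone can enolise only toward its methyl group (C4 is quaternary), and the electron-poor alkenes do not react with NBS at −78 °C.

Step 14
Reactants: 26 (1R,3R)-3-(acetyloxy)-5-bromo-3-methyl-1-[(2R,3S)-4-methylidene-2-{(2S)-2-methyl-3-[(triethylsilyl)oxy]propyl}-5-oxooxolan-3-yl]-4-oxopentyl (2Z)-2-methylbut-2-enoate
Product: 28 (1R,3R)-3-(acetyloxy)-5-bromo-3-methyl-1-{(2R,3S)-4-methylidene-2-[(2S)-2-methyl-3-oxopropyl]-5-oxooxolan-3-yl}-4-oxopentyl (2Z)-2-methylbut-2-enoate, via alkoxysulfonium salt 27 (not isolated)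
Conditions: (COCl)2, DMSO, CH2Cl2, −78 to −40 °C; then iPr2NEt, −78 to 0 °C
Reagents that add atoms: none
Why: Under Swern conditions the primary TES ether is cleaved directly to the alkoxysulfonium ion, which fragments to the C1 aldehyde, and the low temperature and hindered base keep the α-stereocentre C10 from epimerising.

Step 15
Reactants: 28 (1R,3R)-3-(acetyloxy)-5-bromo-3-methyl-1-{(2R,3S)-4-methylidene-2-[(2S)-2-methyl-3-oxopropyl]-5-oxooxolan-3-yl}-4-oxopentyl (2Z)-2-methylbut-2-enoate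
Product: 30 (3aS,4R,6R,9S,10S,11aR)-6-(acetyloxy)-9-hydroxy-6,10-dimethyl-3-methylidene-2,7-dioxododecahydrocyclodeca[b]furan-4-yl (2Z)-2-methylbut-2-enoate (CNP0141210.1), via samarium enolate 29 (not isolated)
Conditions: SmI2 (2.2 equiv), THF (0.002 M, slow addition), −78 °C; aq NH4Cl at −78 °C
Reagents that add atoms: none
Why: SmI2-mediated intramolecular Reformatsky-type aldol, in which the Sm(III) enolate formed from the bromoketone adds through a chelated chair to the Felkin–Anh face of the α-methyl aldehyde, closing the ten-membered ring and setting C1 as S (1,2-syn to the C10 methyl).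

**Compound list**

1 | (R)-3-bromo-2-methylpropan-1-ol | BrC[C@H](C)CO | starting material
2 | [(2R)-3-bromo-2-methylpropoxy]triethylsilane | BrC[C@H](C)CO[Si](CC)(CC)CC | intermediate
3 | {(2R)-2-methyl-3-[(triethylsilyl)oxy]propyl}magnesium bromide | Br[Mg]C[C@H](C)CO[Si](CC)(CC)CC | intermediate
4 | (3S)-3-methyl-4-[(triethylsilyl)oxy]butanal | O=CC[C@H](C)CO[Si](CC)(CC)CC | intermediate
5 | hex-1-yne | C#CCCCC | starting material
6 | dicyclohexyl[(1E)-hex-1-en-1-yl]borane | CCCC/C=C/B(C1CCCCC1)C1CCCCC1 | intermediate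
7 | [(1E)-hex-1-en-1-yl](methyl)zinc | CCCC/C=C/[Zn]C | intermediate
8 | (2S,4R,5E)-2-methyl-1-[(triethylsilyl)oxy]dec-5-en-4-ol | O[C@@H](/C=C/CCCC)C[C@H](C)CO[Si](CC)(CC)CC | intermediate
9 | 2-(bromomethyl)prop-2-enoic acid | C=C(CBr)C(=O)O | starting material
10 | 2-(bromomethyl)prop-2-enoyl chloride | C=C(CBr)C(Cl)=O | intermediate
11 | (2S,4R,5E)-2-methyl-1-[(triethylsilyl)oxy]dec-5-en-4-yl 2-(bromomethyl)prop-2-enoate | C=C(CBr)C(=O)O[C@@H](/C=C/CCCC)C[C@H](C)CO[Si](CC)(CC)CC | intermediate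
12 | (5R)-3-(bromomethyl)-5-{(2S)-2-methyl-3-[(triethylsilyl)oxy]propyl}furan-2(5H)-one | O=C1O[C@H](C[C@H](C)CO[Si](CC)(CC)CC)C=C1CBr | intermediate
13 | S-ethyl ethanethioate | CCSC(C)=O | starting material
14 | lithium 1-(ethylsulfanyl)ethen-1-olate | [Li]OC(=C)SCC | intermediate
15 | {[1-(ethylsulfanyl)ethenyl]oxy}(trimethyl)silane | C=C(O[Si](C)(C)C)SCC | intermediate
16 | butane-2,3-dione | CC(=O)C(C)=O | starting material
17 | S-ethyl (3R)-3-methyl-4-oxo-3-[(trimethylsilyl)oxy]pentanethioate | CC(=O)[C@](C)(O[Si](C)(C)C)CC(=O)SCC | intermediate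
18 | S-ethyl (3R)-3-hydroxy-3-methyl-4-oxopentanethioate | CC(=O)[C@](C)(O)CC(=O)SCC | intermediate
19 | S-ethyl (3R)-3-(acetyloxy)-3-methyl-4-oxopentanethioate | CC(=O)[C@](C)(OC(C)=O)CC(=O)SCC | intermediate
20 | (3R)-3-methyl-1,4-dioxopentan-3-yl acetate [(3R)-3-acetoxy-3-methyl-4-oxopentanal] | CC(=O)[C@](C)(OC(C)=O)CC=O | intermediate
21 | dichloro({(5R)-5-[(2S)-2-methyl-3-(triethylsilyloxy)propyl]-2-oxo-2,5-dihydrofuran-3-yl}methyl)chromium(III) | O=C1O[C@H](C[C@H](C)CO[Si](CC)(CC)CC)C=C1C[Cr](Cl)Cl | intermediate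
22 | (4R,5R)-4-[(1S,3R)-3-(acetyloxy)-1-hydroxy-3-methyl-4-oxopentyl]-3-methylidene-5-{(2S)-2-methyl-3-[(triethylsilyl)oxy]propyl}oxolan-2-one | C=C1C(=O)O[C@H](C[C@H](C)CO[Si](CC)(CC)CC)[C@H]1[C@@H](O)C[C@@](C)(OC(C)=O)C(C)=O | intermediate
23 | (2Z)-2-methylbut-2-enoic acid (angelic acid) | C/C=C(/C)C(=O)O | starting material
24 | (1R,3R)-3-(acetyloxy)-3-methyl-1-[(2R,3S)-4-methylidene-2-{(2S)-2-methyl-3-[(triethylsilyl)oxy]propyl}-5-oxooxolan-3-yl]-4-oxopentyl (2Z)-2-methylbut-2-enoate | C=C1C(=O)O[C@H](C[C@H](C)CO[Si](CC)(CC)CC)[C@H]1[C@H](OC(=O)/C(C)=C\C)C[C@@](C)(OC(C)=O)C(C)=O | intermediate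
25 | (1R,3R)-3-(acetyloxy)-3-methyl-1-[(2R,3S)-4-methylidene-2-{(2S)-2-methyl-3-[(triethylsilyl)oxy]propyl}-5-oxooxolan-3-yl]-4-[(trimethylsilyl)oxy]pent-4-en-1-yl (2Z)-2-methylbut-2-enoate | C=C1C(=O)O[C@H](C[C@H](C)CO[Si](CC)(CC)CC)[C@H]1[C@H](OC(=O)/C(C)=C\C)C[C@@](C)(OC(C)=O)C(=C)O[Si](C)(C)C | intermediate
26 | (1R,3R)-3-(acetyloxy)-5-bromo-3-methyl-1-[(2R,3S)-4-methylidene-2-{(2S)-2-methyl-3-[(triethylsilyl)oxy]propyl}-5-oxooxolan-3-yl]-4-oxopentyl (2Z)-2-methylbut-2-enoate | C=C1C(=O)O[C@H](C[C@H](C)CO[Si](CC)(CC)CC)[C@H]1[C@H](OC(=O)/C(C)=C\C)C[C@@](C)(OC(C)=O)C(=O)CBr | intermediate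
27 | alkoxy(dimethyl)sulfonium chloride of 26 (the O–SiEt3 group replaced by O–S+(CH3)2 Cl−) | C=C1C(=O)O[C@H](C[C@H](C)CO[S+](C)C)[C@H]1[C@H](OC(=O)/C(C)=C\C)C[C@@](C)(OC(C)=O)C(=O)CBr.[Cl-] | intermediate
28 | (1R,3R)-3-(acetyloxy)-5-bromo-3-methyl-1-{(2R,3S)-4-methylidene-2-[(2S)-2-methyl-3-oxopropyl]-5-oxooxolan-3-yl}-4-oxopentyl (2Z)-2-methylbut-2-enoate | C=C1C(=O)O[C@H](C[C@H](C)C=O)[C@H]1[C@H](OC(=O)/C(C)=C\C)C[C@@](C)(OC(C)=O)C(=O)CBr | intermediate
29 | diiodosamarium(III) enolate of 28 (C2=C3–O–SmI2 in place of the bromomethyl ketone) | C=C1C(=O)O[C@H](C[C@H](C)C=O)[C@H]1[C@H](OC(=O)/C(C)=C\C)C[C@@](C)(OC(C)=O)C(=C)O[Sm](I)I | intermediate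
30 | (3aS,4R,6R,9S,10S,11aR)-6-(acetyloxy)-9-hydroxy-6,10-dimethyl-3-methylidene-2,7-dioxododecahydrocyclodeca[b]furan-4-yl (2Z)-2-methylbut-2-enoate; germacrane descriptors 1S,4R,6R,7S,8R,10S | C=C1C(=O)O[C@@H]2C[C@H](C)[C@@H](O)CC(=O)[C@](C)(OC(C)=O)C[C@@H](OC(=O)/C(C)=C\C)[C@@H]12 | target

**Step count and risks**

Total step count: 15.
Longest linear sequence: 10 steps (1, 2, 3, 5, 6, 11, 12, 13, 14, 15).

The three steps most likely to fail:

Step 11 (Nozaki–Hiyama coupling). The β-acetoxy aldehyde 20 can lose acetic acid. The chromium alkoxide of the product can translactonise onto C12 or take the acetyl group from O4. The facial and anti selectivities rest on the chair model. Fallback: setting out from 12, Pd-catalysed borylation (B2pin2, Pd2(dba)3, THF, 50 °C) gives the isolable allylboronate (5R)-5-{(2S)-2-methyl-3-[(triethylsilyl)oxy]propyl}-3-[(4,4,5,5-tetramethyl-1,3,2-dioxaborolan-2-yl)methyl]furan-2(5H)-one F1. This adds to 20 under Sc(OTf)3 catalysis (toluene, −78 to 0 °C) through a closed six-membered transition state of the same anti, trans sense, delivering a non-nucleophilic borate, and the route is rejoined at 22.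

Step 12 (Mitsunobu inversion). The C6 carbinol is hindered and can close onto the C3 ketone as a hemiketal. Elimination toward C7 and phosphine-induced angelate-to-tiglate isomerisation are possible. Fallback: setting out from 22, mesylation (MsCl, Et3N, CH2Cl2, −20 °C) gives (1S,3R)-3-(acetyloxy)-3-methyl-1-[(2R,3S)-4-methylidene-2-{(2S)-2-methyl-3-[(triethylsilyl)oxy]propyl}-5-oxooxolan-3-yl]-4-oxopentyl methanesulfonate F2. SN2 displacement with caesium angelate and 18-crown-6 (toluene, 60 °C) then inverts C6 without any phosphine present and comes back to the route at 24.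

Step 15 (SmI2 macrocyclisation). Ten-membered ring strain may divert the samarium enolate to simple debromination. Excess SmI2 can cleave the α-acetoxy ketone or give the ketyl of the aldehyde. The C1 selectivity depends on Felkin control surviving in the macrocyclic transition state. Fallback: setting out from 24 and omitting the bromination, direct Swern oxidation of the TES ether gives the keto-aldehyde (1R,3R)-3-(acetyloxy)-3-methyl-1-{(2R,3S)-4-methylidene-2-[(2S)-2-methyl-3-oxopropyl]-5-oxooxolan-3-yl}-4-oxopentyl (2Z)-2-methylbut-2-enoate F3. This is cyclised by a boron-mediated aldol (Cy2BCl, Et3N, Et2O, −78 °C, syringe-pump addition at 0.002 M, non-oxidative work-up), relying on the methyl ketone being enolised much faster than the α-branched aldehyde, and arrives directly at 30.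

Further compounds
F1 | step 11 | (5R)-5-{(2S)-2-methyl-3-[(triethylsilyl)oxy]propyl}-3-[(4,4,5,5-tetramethyl-1,3,2-dioxaborolan-2-yl)methyl]furan-2(5H)-one | O=C1O[C@H](C[C@H](C)CO[Si](CC)(CC)CC)C=C1CB1OC(C)(C)C(C)(C)O1
F2 | step 12 | (1S,3R)-3-(acetyloxy)-3-methyl-1-[(2R,3S)-4-methylidene-2-{(2S)-2-methyl-3-[(triethylsilyl)oxy]propyl}-5-oxooxolan-3-yl]-4-oxopentyl methanesulfonate | C=C1C(=O)O[C@H](C[C@H](C)CO[Si](CC)(CC)CC)[C@H]1[C@@H](OS(C)(=O)=O)C[C@@](C)(OC(C)=O)C(C)=O
F3 | step 15 | (1R,3R)-3-(acetyloxy)-3-methyl-1-{(2R,3S)-4-methylidene-2-[(2S)-2-methyl-3-oxopropyl]-5-oxooxolan-3-yl}-4-oxopentyl (2Z)-2-methylbut-2-enoate | C=C1C(=O)O[C@H](C[C@H](C)C=O)[C@H]1[C@H](OC(=O)/C(C)=C\C)C[C@@](C)(OC(C)=O)C(C)=O
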